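**Plan** (labdane numbering throughout)

1. Cuts: C3–Br back to a C3 ketone. The C4 gem-dimethyl group and trans H-5 go back to a 4-methyl-4-en-3-one. Ring B is cut at C5–C6 by a retro-oxy-Cope step that ties C3 to C8. The resulting bicyclo[2.2.2]octene is cut at C3–C8 and C9–C10 (Diels–Alder), and the dienophile goes back to (R)-linalool.
2. Enabling feature: once C8 is bonded to C3, the ring B alkene C7=C8 and the oxygenated C3 of ring A form a 1,5-dien-3-ol, C6=C7–C8–C3(O)–C4=C5. A [3,3] shift then makes C5–C6, fixes the alkene at C7=C8 and leaves a C3/C4 enolate.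
3. Forward: ring A as a silyloxydiene (C1–C5, C10); union with the ten-carbon enal from linalool to the bridged bicycle; methylenation (C6); anionic oxy-Cope to the cis-octalin (ring B closed); dehydrogenation; reductive methylation; ketone to bromide.
4. Stereochemistry: C13 from (R)-linalool. C9 and C10 from the endo, catalyst-controlled cycloaddition of the E enal (chain ends anti to the C10 methyl). C5 by dissolving-metal protonation. C3 by equatorial hydride delivery, then invertive bromination.

Key step: step 9

Assumption: the facial sense of the oxazaborolidine/AlBr3 catalyst in step 6 is taken from the accepted model for 2-substituted enals; if the opposite adduct forms, the enantiomeric catalyst is used with no other change.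

**Step 1**
Reactants: 1 (R)-(−)-linalool
Product: 2 (R)-linalool tert-butyldimethylsilyl ether
Conditions: TBSOTf, 2,6-lutidine, CH2Cl2, −78 to 0 °C
Reagents that add atoms: tert-butyldimethylsilyl trifluoromethanesulfonate CC(C)(C)[Si](C)(C)OS(=O)(=O)C(F)(F)F
Why: Silylation of a tertiary allylic alcohol with a silyl triflate and a hindered base proceeds without ionisation, so C13 keeps its configuration.

**Step 2**
Reactants: 2 (R)-linalool tert-butyldimethylsilyl ether
Product: 3 (2E,6R)-allylic alcohol
Conditions: SeO2 (cat.), t-BuOOH, salicylic acid (cat.), CH2Cl2, rt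
Reagents that add atoms: selenium dioxide O=[Se]=O (catalytic oxygen carrier) and tert-butyl hydroperoxide CC(C)(C)OO
Why: SeO2-catalysed allylic oxidation (ene reaction then [2,3] shift) attacks the E methyl group of the trisubstituted alkene, while the vinyl group has no allylic hydrogen and is spared.

**Step 3**
Reactants: 3 (2E,6R)-allylic alcohol
Product: 4 (2E,6R)-enal
Conditions: Dess–Martin periodinane, NaHCO3, CH2Cl2, 0 °C to rt
Reagents that add atoms: none
Why: Dess–Martin oxidation of a primary allylic alcohol gives the enal under buffered conditions that keep the E geometry and the silyl ether.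

**Step 4**
Reactants: 5 propanal; 6 pent-1-en-3-one
Product: 8 2,4-dimethylcyclohex-2-en-1-one (racemic), via 2-methyl-5-oxoheptanal 7 (not isolated)
Conditions: Et2NH (cat.), neat, 0 °C to rt; then KOH, MeOH/H2O, reflux
Reagents that add atoms: none
Why: Amine-catalysed Michael addition followed by intramolecular aldol condensation (Robinson-type annulation) gives the enone; its single stereocentre is erased in step 5.

**Step 5**
Reactants: 8 2,4-dimethylcyclohex-2-en-1-one
Product: 9 triethylsilyl dienol ether (1-silyloxy-2,4-dimethylcyclohexa-1,3-diene)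
Conditions: TESOTf, Et3N, CH2Cl2, 0 °C to rt
Reagents that add atoms: triethylsilyl trifluoromethanesulfonate CC[Si](CC)(CC)OS(=O)(=O)C(F)(F)F
Why: Soft enolisation under equilibrating conditions removes the γ-hydrogen and gives the linear, fully substituted conjugated dienol silyl ether (thermodynamic silyl dienol ether formation, as with 4-en-3-one steroids).

**Step 6**
Reactants: 4 (2E,6R)-enal; 9 triethylsilyl dienol ether
Product: 10 bicyclo[2.2.2]octene aldehyde (formyl endo; side chain exo)
Conditions: (S)-3,3-diphenyl-1-(2-methylphenyl)tetrahydro-1H,3H-pyrrolo[1,2-c][1,3,2]oxazaborole (10 mol %) activated with AlBr3 (8 mol %), CH2Cl2, −78 to −40 °C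
Reagents that add atoms: none
Why: Chiral Lewis acid-catalysed Diels–Alder reaction in which the silyloxy terminus C3 bonds to the α-carbon C8 and the methyl-bearing terminus C10 to the β-carbon C9; the formyl group goes endo and the chain, trans to it in the E enal, exo, and the catalyst directs the diene to the C2-Re face of the enal, which sets C3, C8, C9 and C10 relative to C13.

**Step 7**
Reactants: 10 bicyclo[2.2.2]octene aldehyde
Product: 11 vinyl bicyclo[2.2.2]octene silyl ether
Conditions: Ph3PCH3Br, KN(SiMe3)2, THF, 0 °C to rt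
Reagents that add atoms: methyltriphenylphosphonium bromide C[P+](c1ccccc1)(c1ccccc1)c1ccccc1.[Br-]
Why: Wittig methylenation of a non-enolisable aldehyde adds C6; the bridgehead silyl ether stays on, so no retro-aldol opening can occur.

**Step 8**
Reactants: 11 vinyl bicyclo[2.2.2]octene silyl ether
Product: 12 bridgehead alcohol
Conditions: HF·pyridine, pyridine, THF, 0 °C
Reagents that add atoms: none
Why: Buffered fluoride cleaves the exposed bridgehead triethylsilyl ether much faster than the tertiary tert-butyldimethylsilyl ether (selective desilylation).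

**Step 9**
Reactants: 12 bridgehead alcohol
Product: 15 cis-fused trimethylsilyl enol ether, via potassium bridgehead alkoxide 13 (not isolated), via potassium enolate 14 (not isolated)
Conditions: KH, 18-crown-6, THF, 0 °C to rt; then Me3SiCl/Et3N, −78 °C
Reagents that add atoms: chlorotrimethylsilane C[Si](C)(C)Cl
Why: Deprotonation gives a 1,5-dien-3-olate (C6=C7–C8–C3(O−)–C4=C5) whose oxyanion weakens the C3–C8 bond, so a concerted [3,3] sigmatropic shift (anionic oxy-Cope rearrangement) breaks C3–C8 and makes C5–C6 at or below room temperature. The closest known reaction type is the anionic oxy-Cope rearrangement of 2-vinylbicyclo[2.2.2]oct-5-en-2-olates to cis-octalones; here the alkoxide sits on the bridgehead end of the breaking bond, which should give the same acceleration. Ring B (C5–C6–C7=C8–C9–C10) is closed by this sigmatropic reorganisation through a boat-like six-atom transition state fixed by the bicycle, not by an exo or endo attack of a chain, and the new alkene is forced to C7=C8. The one new stereocentre, C5, is set suprafacially: C6 can only reach the face of the C4=C5 bridge that is syn to the C8–C9 bridge, so H-5 ends cis to the C10 methyl group; this centre is reset in steps 10 and 11, while C9 and C10 pass through unchanged with the chain anti to the C10 methyl group. The step needs the vinyl group syn to the C4=C5 bridge, which the endo cycloaddition secures, and O-silylation of the regiodefined C3/C4 enolate, which Me3SiCl/Et3N at −78 °C should ensure.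

**Step 10**
Reactants: 15 cis-fused trimethylsilyl enol ether
Product: 16 4-methyl-4-en-3-one (9S,10S,13R)
Conditions: Pd(OAc)2 (1.1 equiv), MeCN, rt
Reagents that add atoms: none
Why: Saegusa–Ito dehydrogenation through the palladium enolate and β-hydride loss from C5 gives the ring-fusion enone and removes the wrongly set C5 centre; neutral conditions keep the C7=C8 alkene out of conjugation.

**Step 11**
Reactants: 16 4-methyl-4-en-3-one
Product: 18 trans-fused 4,4-dimethyl-3-ketone (5S,9S,10S,13R), via lithium enolate 17 (not isolated)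
Conditions: Li, NH3(l)/THF, t-BuOH (1 equiv), −78 °C; then MeI, −78 to −33 °C
Reagents that add atoms: iodomethane CI
Why: Stork reductive alkylation: the β-carbanion at C5 is protonated axially, anti to the C10 methyl group, to give the trans ring fusion, and the regiodefined C3/C4 lithium enolate is C-methylated to the gem-dimethyl ketone; the isolated alkenes and the silyl ether are inert.

**Step 12**
Reactants: 18 trans-fused 4,4-dimethyl-3-ketone
Product: 19 axial 3-alcohol (3S,5S,9S,10S,13R)
Conditions: LiBH(s-Bu)3, THF, −78 °C; aq NH4Cl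
Reagents that add atoms: none
Why: The bulky borohydride attacks the 3-ketone next to the gem-dimethyl group from the equatorial direction, so the hydroxyl group ends axial, anti to the C10 methyl group (substrate-controlled ketone reduction).

**Step 13**
Reactants: 19 axial 3-alcohol
Product: 20 equatorial 3-bromide silyl ether (3R,5S,9S,10S,13R)
Conditions: PPh3, CBr4, toluene, 60 °C
Reagents that add atoms: tetrabromomethane BrC(Br)(Br)Br
Why: Appel bromination: bromide displaces the axial oxyphosphonium group with inversion to give the equatorial bromide, a displacement precedented for axial neopentylic alcohols of 3-oxygenated 4,4-dimethylcyclohexane terpenoids.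

**Step 14**
Reactants: 20 equatorial 3-bromide silyl ether
Product: 21 target CNP0210577.1
Conditions: Bu4NF, THF, 45 °C
Reagents that add atoms: none
Why: Fluoride desilylation frees the tertiary allylic alcohol; the equatorial neopentylic bromide has no antiperiplanar hydrogen and should survive.

**Compound list**

1 | (R)-(−)-linalool, (3R)-3,7-dimethylocta-1,6-dien-3-ol | C=C[C@](C)(O)CCC=C(C)C | starting material
2 | (3R)-3-[(tert-butyldimethylsilyl)oxy]-3,7-dimethylocta-1,6-diene | C=C[C@](C)(O[Si](C)(C)C(C)(C)C)CCC=C(C)C | intermediate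
3 | (2E,6R)-6-[(tert-butyldimethylsilyl)oxy]-2,6-dimethylocta-2,7-dien-1-ol | C=C[C@](C)(O[Si](C)(C)C(C)(C)C)CC/C=C(\C)CO | intermediate
4 | (2E,6R)-6-[(tert-butyldimethylsilyl)oxy]-2,6-dimethylocta-2,7-dienal | C=C[C@](C)(O[Si](C)(C)C(C)(C)C)CC/C=C(\C)C=O | intermediate
5 | propanal | CCC=O | starting material
6 | pent-1-en-3-one | C=CC(=O)CC | starting material
7 | 2-methyl-5-oxoheptanal (racemic) | CCC(=O)CCC(C)C=O | intermediate
8 | 2,4-dimethylcyclohex-2-en-1-one (racemic) | CC1C=C(C)C(=O)CC1 | intermediate
9 | triethyl[(2,4-dimethylcyclohexa-1,3-dien-1-yl)oxy]silane | CC1=CC(C)=C(O[Si](CC)(CC)CC)CC1 | intermediate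
10 | 1-(triethylsilyloxy)-2,4,6-trimethyl-5-[(3R)-3-(tert-butyldimethylsilyloxy)-3-methylpent-4-en-1-yl]bicyclo[2.2.2]oct-2-ene-6-carbaldehyde; formyl syn to the C2=C3 bridge, side chain anti to it; viewed from C1 toward C4 the bridges C2=C3, C6–C5 and C7–C8 follow counterclockwise | C=C[C@](C)(O[Si](C)(C)C(C)(C)C)CC[C@@H]1[C@]2(C)CC[C@@](O[Si](CC)(CC)CC)(C(C)=C2)[C@@]1(C)C=O | intermediate
11 | 6-ethenyl analogue of 10 (same configuration; ethenyl syn to the C2=C3 bridge) | C=C[C@](C)(O[Si](C)(C)C(C)(C)C)CC[C@@H]1[C@]2(C)CC[C@@](O[Si](CC)(CC)CC)(C(C)=C2)[C@@]1(C)C=C | intermediate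
12 | 6-ethenyl-2,4,6-trimethyl-5-[(3R)-3-(tert-butyldimethylsilyloxy)-3-methylpent-4-en-1-yl]bicyclo[2.2.2]oct-2-en-1-ol (configuration as 11) | C=C[C@](C)(O[Si](C)(C)C(C)(C)C)CC[C@@H]1[C@]2(C)CC[C@@](O)(C(C)=C2)[C@@]1(C)C=C | intermediate
13 | potassium alkoxide of 12 | C=C[C@](C)(O[Si](C)(C)C(C)(C)C)CC[C@@H]1[C@]2(C)CC[C@@]([O-])(C(C)=C2)[C@@]1(C)C=C.[K+] | intermediate
14 | potassium C3/C4 enolate of the cis-fused (5R,9S,10S,13R)-13-(tert-butyldimethylsilyloxy)-19-norlabda-7,14-dien-3-one | C=C[C@](C)(O[Si](C)(C)C(C)(C)C)CC[C@H]1C(C)=CC[C@H]2C(C)=C([O-])CC[C@]21C.[K+] | intermediate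
15 | (5R,9S,10S,13R)-13-(tert-butyldimethylsilyloxy)-3-(trimethylsilyloxy)-19-norlabda-3,7,14-triene (cis-fused) | C=C[C@](C)(O[Si](C)(C)C(C)(C)C)CC[C@H]1C(C)=CC[C@H]2C(C)=C(O[Si](C)(C)C)CC[C@]21C | intermediate
16 | (9S,10S,13R)-13-(tert-butyldimethylsilyloxy)-19-norlabda-4,7,14-trien-3-one | C=C[C@](C)(O[Si](C)(C)C(C)(C)C)CC[C@H]1C(C)=CCC2=C(C)C(=O)CC[C@]21C | intermediate
17 | lithium C3/C4 enolate of the trans-fused (5S,9S,10S,13R)-13-(tert-butyldimethylsilyloxy)-19-norlabda-7,14-dien-3-one | C=C[C@](C)(O[Si](C)(C)C(C)(C)C)CC[C@H]1C(C)=CC[C@@H]2C(C)=C([O-])CC[C@]21C.[Li+] | intermediate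
18 | (5S,9S,10S,13R)-13-(tert-butyldimethylsilyloxy)labda-7,14-dien-3-one (trans-fused; chain at C9 anti to the C10 methyl) | C=C[C@](C)(O[Si](C)(C)C(C)(C)C)CC[C@H]1C(C)=CC[C@@H]2C(C)(C)C(=O)CC[C@]21C | intermediate
19 | (3S,5S,9S,10S,13R)-13-(tert-butyldimethylsilyloxy)labda-7,14-dien-3-ol (axial hydroxyl) | C=C[C@](C)(O[Si](C)(C)C(C)(C)C)CC[C@H]1C(C)=CC[C@@H]2C(C)(C)[C@@H](O)CC[C@]21C | intermediate
20 | (3R,5S,9S,10S,13R)-3-bromo-13-(tert-butyldimethylsilyloxy)labda-7,14-diene (equatorial bromide) | C=C[C@](C)(O[Si](C)(C)C(C)(C)C)CC[C@H]1C(C)=CC[C@@H]2C(C)(C)[C@H](Br)CC[C@]21C | intermediate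
21 | (3R,5S,9S,10S,13R)-3-bromolabda-7,14-dien-13-ol, CNP0210577.1 | C=C[C@](C)(O)CC[C@H]1C(C)=CC[C@@H]2C(C)(C)[C@H](Br)CC[C@]21C | target

**Step count and risks**

Total steps: 14. Longest linear sequence: 12 (steps 1–3 and 6–14, from linalool).

Steps most likely to fail:

Step 6. The cycloaddition joins a fully substituted silyloxydiene to a trisubstituted enal. The catalyst may fail to override the small intrinsic facial bias, the formyl group may turn exo (that adduct cannot rearrange in step 9), and the acidic catalyst may desilylate the diene or stop at the open-chain Mukaiyama–Michael stage. Fallback, setting out from 8 and 4 and returning at 12: facial control is moved to a covalently bound auxiliary on the diene oxygen and the silyl enol ether is avoided. The potassium dienolate of 8 (KOt-Bu, THF) is O-acylated with (S)-2-methoxy-2-phenylacetyl chloride to give 2,4-dimethylcyclohexa-1,3-dien-1-yl (S)-2-methoxy-2-phenylacetate F1. Cycloaddition of F1 with 4 (BF3·OEt2, CH2Cl2, −40 °C, or heat in toluene) should give the bridgehead ester aldehyde F2, and methylenation as in step 7 the bridgehead ester triene F3. K2CO3 in MeOH then cleaves the ester to alcohol 12.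

Step 13. Backside displacement at the neopentylic C3 is slow. E2 loss of the axial oxyphosphonium group toward C2 and methyl migration from C4 can take over. Fallback, setting out from 18 and returning at 20: the C–H bond at C3 is formed last instead of the C–Br bond. Ketone 18 is condensed with hydrazine (N2H4·H2O, Et3N, EtOH, reflux) to the C3 hydrazone F4. Oxidative bromination (CuBr2, LiOt-Bu, THF, 0 °C) gives the 3,3-dibromide F5. Radical mono-reduction (Bu3SnH, 1.05 equiv, Et3B/air, toluene, −78 °C) should deliver hydrogen to the α-bromo radical from the open axial direction and leave the bromide equatorial, as in 20.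

Step 9. The alkoxide may rearrange incompletely because of ion pairing, cleave the C3–C8 bond heterolytically without reclosure, or be quenched by proton transfer or C-silylation. Fallback, setting out from 11 and returning at 16: the charge-neutral thermal siloxy-Cope rearrangement of silyl ether 11 (1,2-dichlorobenzene, about 200 °C, sealed tube) should give the cis-fused triethylsilyl enol ether F6 directly, without step 8. Pd(OAc)2 in MeCN then converts F6 to enone 16.

**Further compounds**

F1 | step 6 | 2,4-dimethylcyclohexa-1,3-dien-1-yl (S)-2-methoxy-2-phenylacetate | CC1=CC(C)=C(OC(=O)[C@@H](OC)c2ccccc2)CC1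
F2 | step 6 | bridgehead (S)-2-methoxy-2-phenylacetate analogue of aldehyde 10 | C=C[C@](C)(O[Si](C)(C)C(C)(C)C)CC[C@@H]1[C@]2(C)CC[C@@](OC(=O)[C@@H](OC)c3ccccc3)(C(C)=C2)[C@@]1(C)C=O
F3 | step 6 | bridgehead (S)-2-methoxy-2-phenylacetate analogue of triene 11 | C=C[C@](C)(O[Si](C)(C)C(C)(C)C)CC[C@@H]1[C@]2(C)CC[C@@](OC(=O)[C@@H](OC)c3ccccc3)(C(C)=C2)[C@@]1(C)C=C
F4 | step 13 | hydrazone of ketone 18 | C=C[C@](C)(O[Si](C)(C)C(C)(C)C)CC[C@H]1C(C)=CC[C@@H]2C(C)(C)C(=NN)CC[C@]21C
F5 | step 13 | (5S,9S,10S,13R)-3,3-dibromo-13-(tert-butyldimethylsilyloxy)labda-7,14-diene | C=C[C@](C)(O[Si](C)(C)C(C)(C)C)CC[C@H]1C(C)=CC[C@@H]2C(C)(C)C(Br)(Br)CC[C@]21C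
F6 | step 9 | cis-fused triethylsilyl enol ether (triethylsilyl analogue of 15) | C=C[C@](C)(O[Si](C)(C)C(C)(C)C)CC[C@H]1C(C)=CC[C@H]2C(C)=C(O[Si](CC)(CC)CC)CC[C@]21C
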